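The readings were generated by integration with made-up constants; scatter was added.

How much left-handed and right-handed product stand in the flask at 15 d?

1. left-handed product at 15 d, in percent of the left-handed substrate and right-handed substrate together charged
2. right-handed product at 15 d, in percent of the left-handed substrate and right-handed substrate together charged

| setting | theta | delta | flask |
|---|---|---|---|
| left-handed substrate | 0.014 M | 0.022 M | 0.010 M |
| right-handed substrate | 0.014 M | 0.022 M | 0.010 M |
| reagent | 0.022 M | 0.022 M | 0.0220 M |
| free catalyst | 62 µM | 62 µM | 62 µM |
| racemization catalyst | 0.25 mM | 0.25 mM | 0.25 mM |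
| remark | run made earlier | run made earlier |  |
| time |  |  | 15 d |

| run | time / d | left-handed product / % | right-handed product / % |
|---|---|---|---|
| theta | 1.25 | 44.8 | 26.7 |
| theta | 2.50 | 44.9 | 27.1 |
| theta | 4.00 | 46.2 | 27.2 |
| theta | 8.00 | 45.8 | 26.2 |
| theta | 15.0 | 45.6 | 26.9 |
| delta | 1.25 | 30.3 | 17.5 |
| delta | 4.00 | 30.3 | 17.7 |
| delta | 8.00 | 29.7 | 16.9 |
| delta | 10.0 | 30.8 | 17.3 |
| delta | 15.0 | 30.6 | 17.5 |

(readings scatter by 0.3 percentage points)

- free catalyst is single-handed; left-handed substrate and right-handed substrate are mirror images of each other, charged as a racemate, each of them at the stated concentration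
- the numbers in the tables scatter with a standard deviation of 0.3 percentage points

The first rung I can read is the split of the products. I read left-handed over right-handed product as 1.68 at 1.25 d and 1.70 at 15.0 d in the theta run, and 1.75 at 15.0 d in the delta run, so the split looks constant. Next comes product formation: by 1.25 d the theta run reads 44.8% of left-handed product. Its highest later reading, 46.2% at 4.00 d, stands 1.4 points above that against a scatter of 0.3 points, so I allow a small real rise after the first reading. The delta run reads 30.3% at 1.25 d and 30.6% at 15.0 d.

I count one reagent per product, so product is c(reagent) minus a small correction. That correction is 0.00170 M in the theta run and 8.36 × 10⁻⁴ M in the delta run. I assume the loss per product grows as substrate thins, so loss equals a constant times ln(substrate charged over substrate left). This loss constant reads 0.00132 M and 0.00127 M, mean 0.00130 M.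

The flask's reagent exceeds its substrate by 0.00200 M, so substrate left equals loss minus that excess. Guessing the constant as substrate left and averaging once gives 0.00142 M left. My total is 92.9%, which splits into 58.4% and 34.5%.

The forecast, holding that “A competing reagent loss fits”, says 58% (54% to 61%) and 34% (31.5% to 36.5%), on a total of 92 percent against my slightly higher one.

The flask gives 59.6% and 35.7%, inside both ranges.

    reagent + free catalyst + left-handed substrate → free catalyst + left-handed product (k = 2.30 × 10⁵ /M²/h)
    reagent + free catalyst + right-handed substrate → free catalyst + right-handed product (k = 1.20 × 10⁵ /M²/h)
    left-handed substrate + racemization catalyst ⇌ right-handed substrate + racemization catalyst, rate k3*[racemization catalyst]*[left-handed substrate] forward; the back reaction follows from the equilibrium constant (k = 580 /M/h)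
    2 reagent → homo dimer (k = 0.840 /M/h)

The flask holds 0.00146 M of homo dimer at 15.0 d, two reagent each, so 0.00292 M of reagent. The loss constant on the substrate left gives 0.00397 M, more, yet the total stands 2.4 points above mine, less than the forecast's span for left-handed product. For the neighbour flask charged with 0.0055 M of reagent, the constant gives a total of 25.4%; that neighbour holds 17.4% and 9.44%.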